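In a one-step world substrate goes on turning into target until it is gone, and the time allowed is what counts. We hold that picture against the runs so far.

in all of them: enzyme 30 µM (in portions, 2)
- ash: substrate 20 mM; added ligand 44 µM; run made earlier; portions every 2.0 s
- oak: substrate 45 mM; added ligand 44 µM; run made earlier; portions every 2.0 s
- larch: substrate 30 mM; added ligand 66 µM; run made earlier; portions every 2.0 s
- flask: substrate 30 mM; added ligand 44 µM; the portions of enzyme follow each other after 2.0 s, the first at the start; time 30 min

- ash (time / min: substrate / %, target / %): 1.50: 9.5, 65.9; 5.00: 0.2, 71.8; 8.00: 0, 71.4; 12.0: 0.5, 70.9; 20.0: 0, 71.3; 25.0: 0, 70.6; 30.0: 0.8, 71.8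
- oak (time / min: substrate / %, target / %): 2.50: 87.5, 8.6; 4.00: 88.3, 7.9; 6.00: 87.2, 8.5; 8.00: 87.1, 8.6; 12.0: 88.3, 9.1; 20.0: 88.6, 9.3; 30.0: 88.2, 8.2
- larch (time / min: substrate / %, target / %): 6.00: 70.8, 20.5; 12.0: 70.9, 20.6; 20.0: 70.2, 20.6; 25.0: 70.4, 21.4; 30.0: 70.1, 21.3

(readings scatter by 0.5 percentage points)

* share of the substrate used up at 30 min
* target at 30 min, in percent of the substrate charged
* isomer of the product at 30 min, in percent of the substrate charged

It fails at once. The oak run holds 87.5% of substrate at 2.50 min and 88.2% at 30.0 min, so it stops with substrate present, and the larch run is as flat. We take it that the enzyme stops working.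

Perhaps each enzyme makes a fixed count of turnovers, the total turnover number? Averaging the flat readings, substrate stays at 87.9% in oak and 70.5% in larch. That makes 182 turnovers in oak and 295 in larch, more in larch, so the count isn't fixed.

Try the count times the starting substrate: 8.18 M for oak, 8.86 M for larch, still apart. But substrate falls during a run, so we replace its curve by the mean of start and end:

turnover budget = turnovers × (start + end substrate) / 2

oak: 7.68 M; larch: 7.55 M

Their gap is a smaller share than one reading's scatter of 0.5 percentage points makes on oak's consumption. We carry their mean, the turnover budget 7.62 M.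

Doesn't larch hold more added ligand, 66 µM against 44 µM? Yes, yet the two budgets match. Can the ash run finish? Complete use needs 6.67 M, less than the budget, and the last substrate reading of the ash run is 0.8%.

For the flask, solving the budget for conversion:

conversion = 1 − sqrt(1 − 2 × budget × enzyme / substrate²) = 29.8%

With the target share read from the ash run, 71.2%, and the rest of what is consumed taken as isomer, we reckon 21.2% target and 8.59% isomer in the flask, flat from the early readings.

The forecast differs: 44%, 31.5% and 12.5%, on the ground that “Ligand seems to hurt too, since larch gives less than the ash–oak trend implies.”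

The flask gives 29.5% conversion, 21.0% target and 8.39% isomer.

    substrate + enzyme → target + enzyme, rate k1*[substrate]*[enzyme]/(1 + ([substrate]/Km1)) (1.40 mM, k = 43000 M⁻¹ s⁻¹)
    substrate + enzyme → spent catalyst (k = 7.60 M⁻¹ s⁻¹)
    enzyme + added ligand ⇌ idle complex, settled at all times (K = 13000 M⁻¹)
    target ⇌ isomer of the product (K = 0.400, k = 0.0150 s⁻¹)

The flask's own budget, reckoned from that conversion, comes to 7.54 M. Each setting of the flask, moved alone by the same factor, shifts the target at most thus: substrate (20 points), then enzyme (8.1 points), then added ligand (under 0.05 points). For the neighbouring flask with 0.051 mM of enzyme, all else as in the recipe, the budget reckons a conversion of 63.0%, and that flask gives 60.5%.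

The readings are simulated on assumed constants; the scatter is artificial.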